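Ring C is a β-resorcylic acid: C1' (CO2H), C2'/C4' (OH) and C6' (pentyl) form the pattern of a malonate–enone annulation, and the ether carbon C5' is simply the α-carbon of the C4' carbonyl. The diaryl ether oxygen is therefore attached to a non-aromatic carbon first, and ring C is grown around it. The precursor is a (Z)-α-aryloxy enone: non-3-en-2-one carrying the ring A salicylate oxygen on C3. With dibenzyl malonate, one operation forms C1'–C6' (conjugate addition) and C2'–C3' (Claisen closure), giving a 4-aryloxycyclohexane-1,3-dione. Dehydrogenation, isocoumarin construction on ring A and one BBr3 deprotection without heating follow.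

Key step: step 3

Remarks on the chemistry
- Primed locants C1'–C6' are ring C (the benzoic acid ring); unprimed locants are the isocoumarin (rings A and B).
- The enone maps onto ring C as follows: acetyl CH3 → C3', C=O → C4', aryloxy-bearing carbon → C5', alkene CH → C6'. The malonate supplies C1', C2' and the carboxyl carbon.
- The target has no stereocentre; the three sp3 centres made in the key step are transient.
- Assumption: the enone forms mainly as the Z isomer. Any E isomer is carried along, because the alkene geometry is lost in the annulation.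
- The malonate is used as its dibenzyl ester, so the ring C acid is released without heating; 2,4-dihydroxy-6-alkylbenzoic acids lose CO2 when heated. KOtBu is the base, so no nucleophilic alkoxide is present to scramble the esters.
- The enone is assembled by O–H insertion and olefination. This fixes the position of the C=C bond and avoids enolate chemistry next to the ring A ester before the key step.

Step 1
Reactants: 1 methyl 2-hydroxy-4-methoxy-6-methylbenzoate; 2 dimethyl (1-diazo-2-oxopropyl)phosphonate
Product: 3 methyl 2-{[1-(dimethoxyphosphoryl)-2-oxopropyl]oxy}-4-methoxy-6-methylbenzoate (racemic)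
Conditions: Rh2(OAc)4 (1 mol %), ClCH2CH2Cl, 80 °C, slow addition of 2 (1.3 equiv)
Reagents that add atoms: none
Why: Rhodium-catalysed carbene O–H insertion of a diazo ketophosphonate into a phenol is established and neutral, and it installs in one step the ether oxygen, the future C5', the acetyl group and the olefination handle; the new stereocentre is racemic and is removed in step 2.

Step 2
Reactants: 3 methyl 2-{[1-(dimethoxyphosphoryl)-2-oxopropyl]oxy}-4-methoxy-6-methylbenzoate; 4 hexanal
Product: 5 methyl 4-methoxy-2-methyl-6-{[(3Z)-2-oxonon-3-en-3-yl]oxy}benzoate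
Conditions: LiCl, DBU, MeCN, 0 °C → rt
Reagents that add atoms: none
Why: Horner–Wadsworth–Emmons olefination with LiCl/amine activation tolerates the enolisable aldehyde and the ring A ester, can place the C=C bond only at the phosphorus-bearing carbon, and should favour the isomer with pentyl trans to acetyl (Z).

Step 3
Reactants: 5 methyl 4-methoxy-2-methyl-6-{[(3Z)-2-oxonon-3-en-3-yl]oxy}benzoate; 6 dibenzyl malonate
Product: 8 benzyl (1S*,5R*,6S*)-5-[5-methoxy-2-(methoxycarbonyl)-3-methylphenoxy]-2,4-dioxo-6-pentylcyclohexane-1-carboxylate (racemic all-trans), via Michael adduct 7 (not isolated)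
Conditions: KOtBu (1.2 equiv), 6 (1.3 equiv), THF, 0 °C → 65 °C; then 1 M HCl
Reagents that add atoms: none
Why: The potassium enolate of 6 adds to C6' of the enone (C1'–C6' bond), proton transfer moves the charge to the methyl ketone carbon C3', and that enolate closes onto one benzyl ester of the malonate (C2'–C3' bond), the expelled benzyloxide being consumed at once by deprotonation of the 1,3-dione product, which pulls the reversible sequence forward. The closest known reaction is the Michael–Claisen annulation of malonates with alk-3-en-2-ones to 5-alkylcyclohexane-1,3-diones. Ring C closes in a 6-(enolexo)-exo-trig Dieckmann-type mode. C1' and C5' are epimerisable and should settle trans to the C6' pentyl group (all-equatorial) under thermodynamic control, the material is racemic, and all three centres are erased in step 4. The step needs 1,4-addition to an enone whose C5' oxygen donates into the double bond, which is secured by coupling the reversible addition to an irreversible closure, and it needs regioselective acylation, which is secured because only C3' reaches a malonate ester through a six-membered transition state, whereas attack of C5' on the hindered 2,6-disubstituted ring A ester would give a non-enolisable diketone that reverts. The aryloxy group on C5' is never beta to a carbanion, so it cannot be eliminated.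

Step 4
Reactants: 8 benzyl (1S*,5R*,6S*)-5-[5-methoxy-2-(methoxycarbonyl)-3-methylphenoxy]-2,4-dioxo-6-pentylcyclohexane-1-carboxylate
Product: 9 benzyl 4,6-dihydroxy-3-[5-methoxy-2-(methoxycarbonyl)-3-methylphenoxy]-2-pentylbenzoate
Conditions: I2 (0.2 equiv), DMSO, 80 °C; Na2S2O3 (aq) work-up
Reagents that add atoms: none
Why: Iodine-catalysed dehydrogenation of an enolised cyclohexane-1,3-dione (α-iodination, loss of HI, tautomerisation, with DMSO reoxidising iodide) is a known aromatisation of dihydroresorcylates and keeps the steady-state acid level low; the three stereocentres disappear.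

Step 5
Reactants: 9 benzyl 4,6-dihydroxy-3-[5-methoxy-2-(methoxycarbonyl)-3-methylphenoxy]-2-pentylbenzoate
Product: 10 benzyl 4,6-dimethoxy-3-[5-methoxy-2-(methoxycarbonyl)-3-methylphenoxy]-2-pentylbenzoate
Conditions: MeI (4 equiv), K2CO3, DMF, 40 °C
Reagents that add atoms: iodomethane, CI
Why: Williamson O-methylation masks both acidic phenols before the strong-base step, and carbonate leaves the benzyl and methyl esters untouched.

Step 6
Reactants: 11 hexanoyl chloride; 12 N,O-dimethylhydroxylamine hydrochloride
Product: 13 N-methoxy-N-methylhexanamide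
Conditions: K2CO3, H2O/CH2Cl2, 0 °C → rt
Reagents that add atoms: none
Why: Schotten–Baumann N-acylation of the hydroxylamine by an acid chloride is routine and gives the acyl donor that stops at the ketone stage.

Step 7
Reactants: 10 benzyl 4,6-dimethoxy-3-[5-methoxy-2-(methoxycarbonyl)-3-methylphenoxy]-2-pentylbenzoate; 13 N-methoxy-N-methylhexanamide
Product: 16 benzyl 4,6-dimethoxy-3-[5-methoxy-2-(methoxycarbonyl)-3-(2-oxoheptyl)phenoxy]-2-pentylbenzoate, via benzylic organolithium 14 (not isolated), via lithium hemiaminal chelate 15 (not isolated)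
Conditions: LiN(iPr)2 (1.2 equiv), THF, −78 °C; then 13 (2 equiv), −78 → −20 °C; NH4Cl (aq)
Reagents that add atoms: none
Why: Lateral lithiation of an ortho-toluate followed by acylation with an N-methoxy-N-methylamide is well precedented for 2,4-dioxygenated 6-methylbenzoates; the ring A methyl is the most acidic and least hindered benzylic site (the ring C benzylic CH2 is secondary and flanked by the aryloxy group), both esters are shielded by two ortho substituents, and the chelate 15 releases the ketone only on quench.

Step 8
Reactants: 16 benzyl 4,6-dimethoxy-3-[5-methoxy-2-(methoxycarbonyl)-3-(2-oxoheptyl)phenoxy]-2-pentylbenzoate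
Product: 17 benzyl 4,6-dimethoxy-3-[(6-methoxy-1-oxo-3-pentyl-1H-isochromen-8-yl)oxy]-2-pentylbenzoate
Conditions: TsOH·H2O (0.2 equiv), toluene, 110 °C, 4 Å molecular sieves
Reagents that add atoms: none
Why: Acid-catalysed enol lactonisation, in which the aryl-conjugated enol of the benzylic ketone attacks the neighbouring methyl ester (6-exo-trig) and loses methanol to give the conjugated isocoumarin; the benzyl ester and the methyl ethers are stable to catalytic sulfonic acid.

Step 9
Reactants: 17 benzyl 4,6-dimethoxy-3-[(6-methoxy-1-oxo-3-pentyl-1H-isochromen-8-yl)oxy]-2-pentylbenzoate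
Product: 18 4,6-dihydroxy-3-[(6-hydroxy-1-oxo-3-pentyl-1H-isochromen-8-yl)oxy]-2-pentylbenzoic acid
Conditions: BBr3 (8 equiv), CH2Cl2, −78 °C → rt; ice-water
Reagents that add atoms: none
Why: Lewis-acid O-dealkylation with BBr3 cleaves the three aryl methyl ethers and the benzyl ester by O-alkyl scission while the diaryl ether and the isocoumarin lactone are inert, and the acid is freed without heating, so the decarboxylation-prone 2,4-dihydroxybenzoic acid survives.

Compound list
1 | methyl 2-hydroxy-4-methoxy-6-methylbenzoate | COC(=O)c1c(C)cc(OC)cc1O | starting material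
2 | dimethyl (1-diazo-2-oxopropyl)phosphonate | CC(=O)C(=[N+]=[N-])P(=O)(OC)OC | starting material
3 | methyl 2-{[1-(dimethoxyphosphoryl)-2-oxopropyl]oxy}-4-methoxy-6-methylbenzoate (racemic) | COC(=O)c1c(C)cc(OC)cc1OC(C(C)=O)P(=O)(OC)OC | intermediate
4 | hexanal | CCCCCC=O | starting material
5 | methyl 4-methoxy-2-methyl-6-{[(3Z)-2-oxonon-3-en-3-yl]oxy}benzoate | CCCCC/C=C(\Oc1cc(OC)cc(C)c1C(=O)OC)C(C)=O | intermediate
6 | dibenzyl malonate (dibenzyl propanedioate) | O=C(CC(=O)OCc1ccccc1)OCc1ccccc1 | starting material
7 | dibenzyl 2-{3-[5-methoxy-2-(methoxycarbonyl)-3-methylphenoxy]-2-oxononan-4-yl}propanedioate (Michael adduct, racemic diastereomer mixture, not isolated) | CCCCCC(C(Oc1cc(OC)cc(C)c1C(=O)OC)C(C)=O)C(C(=O)OCc1ccccc1)C(=O)OCc1ccccc1 | intermediate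
8 | benzyl (1S*,5R*,6S*)-5-[5-methoxy-2-(methoxycarbonyl)-3-methylphenoxy]-2,4-dioxo-6-pentylcyclohexane-1-carboxylate (racemic, all-trans, one enantiomer drawn) | CCCCC[C@@H]1[C@@H](Oc2cc(OC)cc(C)c2C(=O)OC)C(=O)CC(=O)[C@H]1C(=O)OCc1ccccc1 | intermediate
9 | benzyl 4,6-dihydroxy-3-[5-methoxy-2-(methoxycarbonyl)-3-methylphenoxy]-2-pentylbenzoate | CCCCCc1c(Oc2cc(OC)cc(C)c2C(=O)OC)c(O)cc(O)c1C(=O)OCc1ccccc1 | intermediate
10 | benzyl 4,6-dimethoxy-3-[5-methoxy-2-(methoxycarbonyl)-3-methylphenoxy]-2-pentylbenzoate | CCCCCc1c(Oc2cc(OC)cc(C)c2C(=O)OC)c(OC)cc(OC)c1C(=O)OCc1ccccc1 | intermediate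
11 | hexanoyl chloride | CCCCCC(Cl)=O | starting material
12 | N,O-dimethylhydroxylamine hydrochloride | CNOC.Cl | starting material
13 | N-methoxy-N-methylhexanamide | CCCCCC(=O)N(C)OC | intermediate
14 | 10 lithiated at the ring A benzylic carbon (benzylic organolithium, not isolated) | [Li]Cc1cc(OC)cc(Oc2c(OC)cc(OC)c(C(=O)OCc3ccccc3)c2CCCCC)c1C(=O)OC | intermediate
15 | lithium alkoxide of the tetrahedral adduct of 14 with 13 (N-methoxy-N-methyl hemiaminal chelate, not isolated) | CCCCCC(O[Li])(Cc1cc(OC)cc(Oc2c(OC)cc(OC)c(C(=O)OCc3ccccc3)c2CCCCC)c1C(=O)OC)N(C)OC | intermediate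
16 | benzyl 4,6-dimethoxy-3-[5-methoxy-2-(methoxycarbonyl)-3-(2-oxoheptyl)phenoxy]-2-pentylbenzoate | CCCCCC(=O)Cc1cc(OC)cc(Oc2c(OC)cc(OC)c(C(=O)OCc3ccccc3)c2CCCCC)c1C(=O)OC | intermediate
17 | benzyl 4,6-dimethoxy-3-[(6-methoxy-1-oxo-3-pentyl-1H-isochromen-8-yl)oxy]-2-pentylbenzoate | CCCCCc1cc2cc(OC)cc(Oc3c(OC)cc(OC)c(C(=O)OCc4ccccc4)c3CCCCC)c2c(=O)o1 | intermediate
18 | 4,6-dihydroxy-3-[(6-hydroxy-1-oxo-3-pentyl-1H-isochromen-8-yl)oxy]-2-pentylbenzoic acid (no stereocentre) | CCCCCc1cc2cc(O)cc(Oc3c(O)cc(O)c(C(=O)O)c3CCCCC)c2c(=O)o1 | target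

Total step count: 9
Longest linear sequence: 8 (steps 1–5 and 7–9; step 6 is a one-step side branch)

Steps most likely to fail

Step 3. The conjugate addition may not keep pace: the oxygen on C5' feeds electron density into the enone and the β-pentyl group shields C6', so retro-addition and ester-side reactions of the enolates can take over. The fallback forms the C5'–C6' bond instead, with donor and acceptor exchanged. It sets out from 1, 4 and 6. Phenol 1 is O-alkylated with chloroacetone (K2CO3, KI, acetone, reflux) to methyl 4-methoxy-2-methyl-6-(2-oxopropoxy)benzoate F1. Knoevenagel condensation of 4 with 6 (piperidine, AcOH, toluene, water removal) gives dibenzyl 2-hexylidenepropanedioate F2. Pyrrolidine-catalysed enamine Michael addition of F1, through its aryloxy-bearing carbon, to the doubly activated alkene of F2 gives 7, where the fallback rejoins the route; 7 is then closed to 8 with KOtBu as in step 3.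

Step 7. Acylation may be slower than proton transfer, so that the benzylic anion is quenched by the enolisable amide or condenses with an ester of a second molecule. The fallback sets out from 10 and replaces the acyl donor by an aldehyde followed by oxidation. The anion 14 is trapped at −78 °C with hexanal 4, a much faster electrophile, and quenched cold with AcOH to give benzyl 3-[3-(2-hydroxyheptyl)-5-methoxy-2-(methoxycarbonyl)phenoxy]-4,6-dimethoxy-2-pentylbenzoate F3 (racemic). Oxidation of the secondary alcohol with 2-iodoxybenzoic acid (DMSO, rt) gives 16, where the route is rejoined.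

Step 4. The HI formed in the flask may cleave the α-aryloxy ketone reductively, or cleave the benzyl β-keto ester with loss of CO2, or iodine may substitute C3'. The fallback sets out from 8 and is free of acid and iodide. Silylation with TBSOTf/Et3N (CH2Cl2, 0 °C) gives benzyl 2,4-bis[(tert-butyldimethylsilyl)oxy]-5-[5-methoxy-2-(methoxycarbonyl)-3-methylphenoxy]-6-pentylcyclohexa-1,3-diene-1-carboxylate F4 (racemic, 5,6-trans). DDQ (toluene, rt) dehydrogenates this cyclohexadiene to benzyl 4,6-bis[(tert-butyldimethylsilyl)oxy]-3-[5-methoxy-2-(methoxycarbonyl)-3-methylphenoxy]-2-pentylbenzoate F5. Desilylation with Bu4NF/AcOH (THF, 0 °C) gives 9, where the route is rejoined.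

Further compounds
F1 | step 3 | methyl 4-methoxy-2-methyl-6-(2-oxopropoxy)benzoate | COC(=O)c1c(C)cc(OC)cc1OCC(C)=O
F2 | step 3 | dibenzyl 2-hexylidenepropanedioate | CCCCCC=C(C(=O)OCc1ccccc1)C(=O)OCc1ccccc1
F3 | step 7 | benzyl 3-[3-(2-hydroxyheptyl)-5-methoxy-2-(methoxycarbonyl)phenoxy]-4,6-dimethoxy-2-pentylbenzoate (racemic) | CCCCCC(O)Cc1cc(OC)cc(Oc2c(OC)cc(OC)c(C(=O)OCc3ccccc3)c2CCCCC)c1C(=O)OC
F4 | step 4 | benzyl 2,4-bis[(tert-butyldimethylsilyl)oxy]-5-[5-methoxy-2-(methoxycarbonyl)-3-methylphenoxy]-6-pentylcyclohexa-1,3-diene-1-carboxylate (racemic, 5,6-trans, one enantiomer drawn) | CCCCC[C@@H]1[C@@H](Oc2cc(OC)cc(C)c2C(=O)OC)C(O[Si](C)(C)C(C)(C)C)=CC(O[Si](C)(C)C(C)(C)C)=C1C(=O)OCc1ccccc1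
F5 | step 4 | benzyl 4,6-bis[(tert-butyldimethylsilyl)oxy]-3-[5-methoxy-2-(methoxycarbonyl)-3-methylphenoxy]-2-pentylbenzoate | CCCCCc1c(Oc2cc(OC)cc(C)c2C(=O)OC)c(O[Si](C)(C)C(C)(C)C)cc(O[Si](C)(C)C(C)(C)C)c1C(=O)OCc1ccccc1
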